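The target is cut at the C11–C11′ linker into two trans-fused oxepane–cyclohexane halves that differ only at C8 and in C3 acylation; both descend from one bicycle. Everything rests on a (4+3) annulation of the oxepane (O–C4(Me2)–C3–C2–C1–C10–C5): a cyclohexane carrying C5–OH and a neopentyl C1 carbanion is joined with the intact epoxy-prenyl unit C2–C3–C4, so that C1–C2 alkylation and 7-endo opening of the (S)-epoxide at its gem-dimethyl carbon C4 by the C5 oxygen close the ring in one flask and deliver the C3 carbinol. The precursor is a monocyclic iodo alcohol from a titanocene epoxy-olefin cyclization.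

Key step: step 8

Remark on numbering: the half with the C3 acetate is numbered C1–C11 (oxepane O–C4–C3–C2–C1–C10–C5, cyclohexane C5–C10, linker carbon C11) and the half with the free C3′ hydroxyl C1′–C11′; β is the face of the C10 methyl group, α the opposite face.

Step 1
Reactants: 1 geraniol
Product: 2 geranyl TBS ether
Conditions: TBSCl, imidazole, CH2Cl2, 0 to 23 °C
Reagents that add atoms: tert-butyldimethylsilyl chloride, CC(C)(C)[Si](C)(C)Cl
Why: Silylation of the primary allylic alcohol masks the C11 oxygen, so that only the allylic alcohol made in step 2 can direct the later epoxidation.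

Step 2
Reactants: 2 geranyl TBS ether
Product: 3 E-allylic alcohol
Conditions: SeO2 (cat.), t-BuOOH, salicylic acid (cat.), CH2Cl2, 23 °C
Reagents that add atoms: tert-butyl hydroperoxide, CC(C)(C)OO (oxygen delivered through selenium dioxide, O=[Se]=O)
Why: The selenium dioxide allylic oxidation (ene reaction then [2,3]-shift) should hydroxylate the E-methyl group of the more electron-rich terminal alkene, giving the E-allylic alcohol whose CH2OH carbon becomes C1.

Step 3
Reactants: 3 E-allylic alcohol
Product: 4 epoxy alcohol
Conditions: Ti(OiPr)4 (cat.), L-(+)-diethyl tartrate (cat.), t-BuOOH, 4 Å molecular sieves, CH2Cl2, −20 °C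
Reagents that add atoms: tert-butyl hydroperoxide, CC(C)(C)OO
Why: In the Sharpless asymmetric epoxidation only the alkene of the free allylic alcohol reacts, and the L-(+)-tartrate ligand should give the (2S,3S)-epoxide, which fixes the absolute configuration of the future C5 and C10.

Step 4
Reactants: 4 epoxy alcohol
Product: 5 monocyclic diol
Conditions: Cp2TiCl2, Mn dust, THF, 23 °C; aqueous HCl work-up
Reagents that add atoms: none
Why: In this radical epoxy-olefin cyclization titanocene monochloride Cp2TiCl opens the epoxide to the tertiary C10 radical, which should close 6-endo onto C9 through a chair transition state (C5–O and C9–CH2OTBS equatorial, the bulkier titanium-bound CH2O group on C10 equatorial and the methyl axial), and the C8 radical should end as the exocyclic alkene by titanium-mediated β-hydride elimination.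

Step 5
Reactants: 5 monocyclic diol
Product: 6 iodo alcohol
Conditions: iodine, PPh3, imidazole, toluene, 70 °C
Reagents that add atoms: iodine, [I][I]
Why: The Garegg–Samuelsson (Appel-type) iodination should convert the primary neopentyl hydroxyl selectively, because the secondary C5 hydroxyl next to the quaternary carbon is much more hindered.

Step 6
Reactants: 7 prenol
Product: 8 (S)-3,3-dimethylglycidol
Conditions: Ti(OiPr)4 (cat.), L-(+)-diisopropyl tartrate (cat.), t-BuOOH, 4 Å molecular sieves, CH2Cl2, −20 °C; non-aqueous work-up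
Reagents that add atoms: tert-butyl hydroperoxide, CC(C)(C)OO
Why: The Sharpless asymmetric epoxidation with the L-(+)-tartrate ligand should give the (S)-epoxy alcohol, which sets the future C3 stereocenter by reagent control.

Step 7
Reactants: 8 (S)-3,3-dimethylglycidol
Product: 9 epoxy triflate
Conditions: Tf2O, 2,6-lutidine, CH2Cl2, −78 °C; used at once
Reagents that add atoms: trifluoromethanesulfonic anhydride, O=S(=O)(OS(=O)(=O)C(F)(F)F)C(F)(F)F
Why: Sulfonylation of the primary alcohol turns C2 into a very reactive primary electrophile without touching the stereocenter or the epoxide.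

Step 8
Reactants: 6 iodo alcohol; 9 epoxy triflate
Product: 12 bicyclic oxepanol, via dilithio species 10 (not isolated), via epoxy alcohol 11 (not isolated)
Conditions: t-BuLi (3.1 equiv), Et2O–pentane, −78 °C; 9 (1.3 equiv), −78 to −30 °C; then (CF3)2CHOH, −30 to 23 °C
Reagents that add atoms: none
Why: Deprotonation and iodine–lithium exchange give the γ-lithio alkoxide 10, whose neopentyl C1 carbanion displaces the primary triflate of 9 (SN2 C-alkylation) to form C1–C2 with the (S)-epoxide intact; (CF3)2CHOH then protonates the alkoxide, activates the epoxide by hydrogen bonding and lets the C5 hydroxyl open it at the tertiary carbon C4, which forms O–C4. The closest known reaction types are the alkylation of alkyllithiums with primary alkyl triflates and the fluoroalcohol- or acid-promoted cyclization of hydroxy epoxides at the more substituted carbon of a trisubstituted epoxide. One ring is closed, the oxepane, in the 7-endo-tet mode. No new stereocenter is created: C3 keeps its C–O bond and the S configuration set by the Sharpless epoxidation of 7, C4 is not stereogenic, and the trans ring fusion is already present at C5 and C10 of 6. The step needs attack at C4 (7-endo) in preference to C3 (6-exo), which should be secured by the cation-stabilizing gem-dimethyl group in the ionizing medium and by the configuration of 11, in which 6-exo attack would have to place the C(CH3)2O substituent axial on a trans-fused tetrahydropyran chair. The exocyclic alkene and the silyl ether should not react, and the fluoroalcohol also damps the nucleophilicity of the lithium iodide present.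

Step 9
Reactants: 12 bicyclic oxepanol
Product: 13 bicyclic diol
Conditions: Bu4NF, THF, 23 °C
Reagents that add atoms: none
Why: Fluoride-mediated desilylation frees the C11 hydroxyl and gives the diol from which both halves are made.

Step 10
Reactants: 13 bicyclic diol
Product: 14 keto diol
Conditions: O3, CH2Cl2–MeOH, −78 °C; then Me2S
Reagents that add atoms: ozone, [O-][O+]=O
Why: Ozonolysis with reductive work-up cleaves the only alkene to the C8 ketone.

Step 11
Reactants: 14 keto diol
Product: 16 enone, via keto mesylate 15 (not isolated)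
Conditions: MsCl (1.05 equiv), Et3N, CH2Cl2, −20 °C; then DBU, 23 °C
Reagents that add atoms: none
Why: Selective mesylation of the primary β-hydroxyl followed by E1cB elimination should give the α-methylene ketone in which C11 is the unhindered acceptor terminus.

Step 12
Reactants: 13 bicyclic diol
Product: 17 epoxy diol
Conditions: mCPBA, NaHCO3, CH2Cl2, 0 °C
Reagents that add atoms: 3-chloroperbenzoic acid, OOC(=O)c1cccc(Cl)c1
Why: In the Prilezhaev epoxidation the peracid should approach the exocyclic alkene from the α face, because the axial C10 methyl group shields the β face, which places the C8′ oxygen α.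

Step 13
Reactants: 17 epoxy diol
Product: 19 triflate silyl ether, via hydroxy triflate 18 (not isolated)
Conditions: Tf2O (1.05 equiv), 2,6-lutidine, CH2Cl2, −78 °C; then TESOTf, −78 to −40 °C
Reagents that add atoms: trifluoromethanesulfonic anhydride, O=S(=O)(OS(=O)(=O)C(F)(F)F)C(F)(F)F; triethylsilyl trifluoromethanesulfonate, CC[Si](CC)(CC)OS(=O)(=O)C(F)(F)F
Why: One-pot chemoselective triflation of the primary hydroxyl and silylation of the hindered secondary C3′ hydroxyl activates C11′ and installs the group that keeps O3′ free of acetate at the end.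

Step 14
Reactants: 16 enone; 19 triflate silyl ether
Product: 21 coupled ketone, via iodide 20 (not isolated)
Conditions: NaI, MeCN, 23 °C; then 16, 1,2,3,5-tetrakis(carbazol-9-yl)-4,6-dicyanobenzene (4CzIPN, cat.), Et3N, H2O, blue LEDs, 23 °C
Reagents that add atoms: none
Why: After a Finkelstein exchange, halogen-atom transfer to the amine-derived α-aminoalkyl radical gives the primary C11′ radical, whose Giese addition to the unhindered methylene of the enone forms C11–C11′, and protonation of the resulting enolate from the α face (also the thermodynamic outcome) should place the side chain equatorial at C9.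

Step 15
Reactants: 21 coupled ketone
Product: 22 coupled tertiary alcohol
Conditions: MeLi, CeCl3, THF, −78 °C
Reagents that add atoms: methyllithium, [Li]C
Why: The organocerium 1,2-addition tolerates the enolizable ketone and the epoxide, and the methyl group should enter from the α face (equatorial attack) because the axial C10 methyl blocks axial approach, giving the axial 8β-hydroxyl and the 8α-methyl.

Step 16
Reactants: 22 coupled tertiary alcohol
Product: 23 triol silyl ether
Conditions: LiAlH4, THF, 0 to 60 °C
Reagents that add atoms: none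
Why: Hydride opens the spiro-epoxide at its unhindered CH2 carbon (SN2), which leaves the C8′–O bond untouched and gives the 8′α-hydroxyl with the 8′β-methyl.

Step 17
Reactants: 23 triol silyl ether
Product: 24 triacetate silyl ether
Conditions: Ac2O, 4-(dimethylamino)pyridine, Et3N, 1,2-dichloroethane, 70 °C
Reagents that add atoms: acetic anhydride, CC(=O)OC(C)=O
Why: Forcing nucleophile-catalyzed acylation (Steglich-type) should acetylate the secondary C3 hydroxyl and both tertiary C8 hydroxyls while O3′ stays silylated.

Step 18
Reactants: 24 triacetate silyl ether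
Product: 25 target CNP0169816.1
Conditions: HF·pyridine, THF–pyridine, 0 to 23 °C
Reagents that add atoms: none
Why: Fluoride-mediated cleavage of the triethylsilyl ether should free the C3′ hydroxyl without touching the three acetates.

Compound list
1 | geraniol, (2E)-3,7-dimethylocta-2,6-dien-1-ol | CC(C)=CCC/C(C)=C/CO | starting material
2 | geranyl tert-butyldimethylsilyl (TBS) ether | CC(C)=CCC/C(C)=C/CO[Si](C)(C)C(C)(C)C | intermediate
3 | (2E,6E)-8-(tert-butyldimethylsilyloxy)-2,6-dimethylocta-2,6-dien-1-ol | OC/C(C)=C/CC/C(C)=C/CO[Si](C)(C)C(C)(C)C | intermediate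
4 | [(2S,3S)-3-[(3E)-5-(tert-butyldimethylsilyloxy)-3-methylpent-3-en-1-yl]-2-methyloxiran-2-yl]methanol | OC[C@]1(C)O[C@H]1CC/C(C)=C/CO[Si](C)(C)C(C)(C)C | intermediate
5 | monocyclic diol, (1S,2R,3R)-3-(tert-butyldimethylsilyloxymethyl)-2-(hydroxymethyl)-2-methyl-4-methylidenecyclohexan-1-ol (C5 hydroxyl equatorial, C10 methyl axial and cis to it, C9 CH2OTBS equatorial) | OC[C@]1(C)[C@@H](O)CCC(=C)[C@H]1CO[Si](C)(C)C(C)(C)C | intermediate
6 | iodo alcohol, 5 with CH2I in place of the C1 CH2OH, same configuration | IC[C@]1(C)[C@@H](O)CCC(=C)[C@H]1CO[Si](C)(C)C(C)(C)C | intermediate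
7 | prenol, 3-methylbut-2-en-1-ol | CC(C)=CCO | starting material
8 | [(2S)-3,3-dimethyloxiran-2-yl]methanol | OC[C@@H]1OC1(C)C | intermediate
9 | [(2S)-3,3-dimethyloxiran-2-yl]methyl trifluoromethanesulfonate | FC(F)(F)S(=O)(=O)OC[C@@H]1OC1(C)C | intermediate
10 | dilithio species, C1-lithio lithium C5-alkoxide derived from 6 (not isolated) | [Li]C[C@]1(C)[C@@H](O[Li])CCC(=C)[C@H]1CO[Si](C)(C)C(C)(C)C | intermediate
11 | epoxy alcohol, 6 with the iodine replaced by the CH2-[(2S)-3,3-dimethyloxiran-2-yl] group (not isolated) | CC1(C)O[C@H]1CC[C@]1(C)[C@@H](O)CCC(=C)[C@H]1CO[Si](C)(C)C(C)(C)C | intermediate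
12 | bicyclic oxepanol, trans-fused 2,2-dimethyloxepan-3-ol/cyclohexane with 3α-OH (3S), 5α-H, 10β-CH3, 9β-CH2OTBS and C8 exocyclic methylene | O[C@H]1CC[C@]2(C)[C@H](CCC(=C)[C@H]2CO[Si](C)(C)C(C)(C)C)OC1(C)C | intermediate
13 | bicyclic diol, 12 with free C11 hydroxyl | O[C@H]1CC[C@]2(C)[C@H](CCC(=C)[C@H]2CO)OC1(C)C | intermediate
14 | keto diol, 13 with a C8 ketone in place of the methylene | O[C@H]1CC[C@]2(C)[C@H](CCC(=O)[C@H]2CO)OC1(C)C | intermediate
15 | keto mesylate, C11 methanesulfonate of 14 (not isolated) | O[C@H]1CC[C@]2(C)[C@H](CCC(=O)[C@H]2COS(C)(=O)=O)OC1(C)C | intermediate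
16 | enone, C8 ketone with C9=C11H2 methylene and free 3α-hydroxyl | O[C@H]1CC[C@]2(C)[C@H](CCC(=O)C2=C)OC1(C)C | intermediate
17 | epoxy diol, 13 with the C8′ methylene converted into a spiro-epoxide, oxygen on the α face | O[C@H]1CC[C@]2(C)[C@H](CC[C@@]3(CO3)[C@H]2CO)OC1(C)C | intermediate
18 | hydroxy triflate, C11′ triflate of 17 (not isolated) | O[C@H]1CC[C@]2(C)[C@H](CC[C@@]3(CO3)[C@H]2COS(=O)(=O)C(F)(F)F)OC1(C)C | intermediate
19 | triflate silyl ether, C11′ triflate and 3′α-triethylsilyl ether of 17 | CC[Si](CC)(CC)O[C@H]1CC[C@]2(C)[C@H](CC[C@@]3(CO3)[C@H]2COS(=O)(=O)C(F)(F)F)OC1(C)C | intermediate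
20 | iodide, C11′ iodide corresponding to 19 (not isolated) | CC[Si](CC)(CC)O[C@H]1CC[C@]2(C)[C@H](CC[C@@]3(CO3)[C@H]2CI)OC1(C)C | intermediate
21 | coupled ketone, unprimed half with C8 ketone and 3α-OH, primed half with 8′α-spiro-epoxide and 3′α-OTES, CH2CH2 linker | O[C@H]1CC[C@]2(C)[C@H](CCC(=O)[C@H]2CC[C@H]2[C@]3(C)CC[C@H](O[Si](CC)(CC)CC)C(C)(C)O[C@H]3CC[C@@]24CO4)OC1(C)C | intermediate
22 | coupled tertiary alcohol, 21 with 8β-OH and 8α-CH3 in place of the ketone | O[C@H]1CC[C@]2(C)[C@H](CC[C@@](C)(O)[C@H]2CC[C@H]2[C@]3(C)CC[C@H](O[Si](CC)(CC)CC)C(C)(C)O[C@H]3CC[C@@]24CO4)OC1(C)C | intermediate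
23 | triol silyl ether, 3α-OH, 8β-OH, 8′α-OH (8′β-CH3), 3′α-OTES | O[C@H]1CC[C@]2(C)[C@H](CC[C@@](C)(O)[C@H]2CC[C@H]2[C@]3(C)CC[C@H](O[Si](CC)(CC)CC)C(C)(C)O[C@H]3CC[C@]2(C)O)OC1(C)C | intermediate
24 | triacetate silyl ether, 3,8,8′-tri-O-acetyl-3′-O-triethylsilyl compound | CC(=O)O[C@H]1CC[C@]2(C)[C@H](CC[C@@](C)(OC(C)=O)[C@H]2CC[C@H]2[C@]3(C)CC[C@H](O[Si](CC)(CC)CC)C(C)(C)O[C@H]3CC[C@]2(C)OC(C)=O)OC1(C)C | intermediate
25 | CNP0169816.1 | CC(=O)O[C@H]1CC[C@]2(C)[C@H](CC[C@@](C)(OC(C)=O)[C@H]2CC[C@H]2[C@]3(C)CC[C@H](O)C(C)(C)O[C@H]3CC[C@]2(C)OC(C)=O)OC1(C)C | target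

Total step count: 18. Longest linear sequence: 14 steps (steps 1–5, 8, 9, then 12–13 or 10–11, then 14–18).

Steps most likely to fail

Step 8. The hindered organolithium may alkylate incompletely, and in the ring-closing stage the epoxide may be opened in the 6-exo sense, by elimination to the allylic alcohol or by iodide. The fallback closes the oxepane by a sulfonyl-directed 7-endo cyclization instead. It sets out from 6: the dilithio species 10 would be trapped with paraformaldehyde to give the homologated diol F1. One-pot triflation and triethylsilylation (Tf2O, 2,6-lutidine, then TESOTf) would give the triflate F2. Lithiated 2,2-dimethyl-3-(phenylsulfonyl)oxirane (n-BuLi, THF–DMPU, −100 °C) would be alkylated by F2 to give the epoxy sulfone F3, in which the sulfonyl group leaves only C4 open to attack. TsOH·H2O in CHCl3 would remove both silyl groups and close the ring with loss of benzenesulfinic acid to the hydroxy oxepanone F4. Corey–Bakshi–Shibata reduction with the (R)-methyl oxazaborolidine and catecholborane at −78 °C would then give 13, where the route is rejoined.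

Step 14. The hindered primary radical may be reduced before it adds, may undergo an intramolecular hydrogen shift, or the enone may oligomerize. The fallback joins the halves by a polar sulfone alkylation. It sets out from 13: PhSSPh and PBu3 would give the sulfide F5, and H2O2 with catalytic (NH4)6Mo7O24 would give the sulfone F6. Its dianion (n-BuLi, THF–HMPA, −78 °C) would be alkylated with triflate 19 to give the coupled sulfone F7. Lithium in liquid ammonia would remove the sulfonyl group and open the epoxide reductively to the alkene triol F8. Ozonolysis would give the ketone F9, and MeLi/CeCl3 would give 23, where the route is rejoined.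

Step 4. The tertiary C10 radical is planar, so facial control at C10 may be lost, and regiocontrol in the alkene-forming termination may be incomplete. The fallback is a stereospecific cationic cyclization. It sets out from 4: TESCl and imidazole would give the bis-silyl epoxide F10. ZrCl4 in CH2Cl2 at −20 °C would open the epoxide with anti attack of the alkene on C10, so that the E geometry of 3 fixes the CH2O group equatorial, and give the cyclized alcohol F11. Pyridinium p-toluenesulfonate in MeOH would remove the primary triethylsilyl group selectively and return to 5.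

Further compounds
F1 | step 8 | homologated diol, 5 with CH2CH2OH in place of CH2OH at C10 | OCC[C@]1(C)[C@@H](O)CCC(=C)[C@H]1CO[Si](C)(C)C(C)(C)C
F2 | step 8 | triflate of F1 with C5 triethylsilyl ether | FC(F)(F)S(=O)(=O)OCC[C@]1(C)[C@@H](O[Si](CC)(CC)CC)CCC(=C)[C@H]1CO[Si](C)(C)C(C)(C)C
F3 | step 8 | epoxy sulfone, 2,2-dimethyl-3-(phenylsulfonyl)oxirane alkylated at C3 by F2 (mixture at the sulfonyl carbon) | CC1(C)OC1(CC[C@]1(C)[C@@H](O[Si](CC)(CC)CC)CCC(=C)[C@H]1CO[Si](C)(C)C(C)(C)C)S(=O)(=O)c1ccccc1
F4 | step 8 | hydroxy oxepanone, 3-ketone corresponding to 13 | O=C1CC[C@]2(C)[C@H](CCC(=C)[C@H]2CO)OC1(C)C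
F5 | step 14 | C11 phenyl sulfide of 13 | O[C@H]1CC[C@]2(C)[C@H](CCC(=C)[C@H]2CSc2ccccc2)OC1(C)C
F6 | step 14 | C11 phenyl sulfone of 13 | O[C@H]1CC[C@]2(C)[C@H](CCC(=C)[C@H]2CS(=O)(=O)c2ccccc2)OC1(C)C
F7 | step 14 | coupled sulfone (mixture at C11) | O[C@H]1CC[C@]2(C)[C@H](CCC(=C)[C@H]2C(S(=O)(=O)c2ccccc2)C[C@H]2[C@]3(C)CC[C@H](O[Si](CC)(CC)CC)C(C)(C)O[C@H]3CC[C@@]24CO4)OC1(C)C
F8 | step 14 | alkene triol, C8 exocyclic methylene, 8′α-OH, 3′α-OTES | O[C@H]1CC[C@]2(C)[C@H](CCC(=C)[C@H]2CC[C@H]2[C@]3(C)CC[C@H](O[Si](CC)(CC)CC)C(C)(C)O[C@H]3CC[C@]2(C)O)OC1(C)C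
F9 | step 14 | ketone, C8 ketone with 8′α-OH and 3′α-OTES | O[C@H]1CC[C@]2(C)[C@H](CCC(=O)[C@H]2CC[C@H]2[C@]3(C)CC[C@H](O[Si](CC)(CC)CC)C(C)(C)O[C@H]3CC[C@]2(C)O)OC1(C)C
F10 | step 4 | triethylsilyl ether of 4 | CC[Si](CC)(CC)OC[C@]1(C)O[C@H]1CC/C(C)=C/CO[Si](C)(C)C(C)(C)C
F11 | step 4 | cyclized alcohol, C1 triethylsilyl ether of 5 | CC[Si](CC)(CC)OC[C@]1(C)[C@@H](O)CCC(=C)[C@H]1CO[Si](C)(C)C(C)(C)C
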